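Assumption: rotation about the C8–C3' biaryl bond is taken to be fast at room temperature (three ortho substituents, one of them the pyranone ring oxygen), so the target is a single achiral compound and no axial configuration has to be set.

## The problem

The target 22 is a biflavone in which C8 of a chrysoeriol unit is bonded to C3' of ring B of an apigenin unit. It has no stereocenter, so no stereo element has to control another; the difficulty lies in connectivity and in telling the oxygens apart. The aryl group must sit at C8 and not at C6 of a 5,7-dioxygenated chromone. Electrophiles distinguish these two positions only weakly, and hot acid can interchange them by ring opening and reclosure once the 5-hydroxyl is free (Wessely–Moser rearrangement). Six phenols must be set free at the end beside one guaiacyl methyl ether that must stay. The groups at risk on the way are the pyranone rings, which open with strong nucleophiles and are reduced under forcing conditions, and the tri-ortho-substituted biaryl bond, which is hindered in any cross-coupling. The feature that opens the route is that C4, C3 and C2 of the apigenin unit form a 1,3-dicarbonyl equivalent between ring A, which bears oxygen at both positions ortho to C4, and ring B. Such a unit is the reduced and hydrolysed form of a 3,5-diarylisoxazole, and the two ortho oxygens are exactly what makes the required aryl nitrile oxide long-lived.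

## Retrosynthesis

**22 from 21.** The six O–isopropyl bonds are cut. All phenols are carried as isopropyl ethers because a boron trihalide at low temperature cleaves secondary alkyl aryl ethers and leaves methyl ethers. Methyl protection could not be told from the natural methoxy group, and benzyl ethers would restrict the reductive step that opens the isoxazole. The forward step must strip six ethers without touching the methoxy group and without the hot acid that could move the C8 aryl group to C6.

**21 from 19 and 18.** The apigenin pyranone is cut at O1–C2, and its C4 carbonyl is traced back to the amino carbon of enaminone 19, which is the ring-opened form of isoxazole 18. Against a cut at C2–C3 (acyl transfer), this keeps the three-carbon bridge as one robust heterocycle until the biaryl and the chrysoeriol unit are complete. The forward sequence needs an N–O reduction that spares the chromone. It then needs one acid treatment that hydrolyses the vinylogous amide, frees the ring A phenol and closes ring C through the hydroxyaryl diketone 20.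

**18 from 17 and 12.** This is the key cut: the isoxazole C3–C4 bond (the future C4–C3 bond of the apigenin unit) and the O–C5 bond. It divides the molecule into the small ring A nitrile oxide 17 and the alkyne 12, which carries the finished chrysoeriol unit. The union needs no base, acid or metal, and the substitution pattern of a terminal alkyne fixes the regiochemistry. The forward reaction must be faster than dimerisation or rearrangement of the dipole and must leave the pyranone double bond alone.

**17 from 16, 15, 14 and 13.** Only functional groups change: nitrile oxide from aldoxime 16 by dehydrogenation, oxime from aldehyde 15. The three oxygens of 13 are differentiated through the hydrogen-bonded ortho hydroxyl, which stays free in the di-O-isopropylation to 14. It is then capped as the methoxymethyl ether in 15, because it is the oxygen that becomes O1 and must fall off in the acid step.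

**12 from 11, and 11 from 7 and 10.** The alkyne is traced to aldehyde 11 by one-carbon homologation, and the biaryl bond is cut into 8-iodoflavone 7 and arylboronate 10. The aldehyde is the coupling-stable form of the alkyne. The halide is placed on the more hindered partner, where oxidative addition suffers least. The forward coupling must form a tri-ortho-substituted biaryl.

**10 from 9 and 8.** The carbon–boron bond is cut back to bromide 9, the isopropyl ether of commercial 8.

**7 from 6, 6 from 3 and 5, then 3 from 2 and 1, and 5 from 4.** The chrysoeriol pyranone is opened at O1–C2 to chalcone 6 and then at the enone C=C to iodoacetophenone 3 and aldehyde 5. The iodine is placed at the acetophenone stage (3 from 2), where one open position lies between hydroxyl and isopropoxy and the other between two isopropoxy groups. Because 6 has a single free phenol, the cyclisation can only put the iodine at C8. Compounds 2 and 5 are the isopropyl ethers of 1 and 4.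

## Roads not taken

**Alternative 1:** Both pyranones are cut at C2–C3 at once. The forward key step is a two-fold Baker–Venkataraman rearrangement of the biaryl bis(acetophenone) diester A2. Excess base forms two enolates, and each takes the aroyl group from the neighbouring phenol ester, giving the bis(1,3-diketone) A1 with two free ortho phenols and no new ring. Acid would then close both rings.
- Merits: this is the most thoroughly tested flavone construction, it needs no metal after the biaryl bond, and two pyranones arise from one rearrangement and one cyclodehydration. In step count it is at least equal to the chosen plan and probably shorter, and it avoids nitrile oxide chemistry.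
- Weak points: A2 must be built on a biaryl that already carries an enolisable hydroxyacetophenone. Two different hindered esters are needed, one on a phenol flanked by an acetyl group and the biaryl. Under excess base the two acyl transfers need not keep pace, ester cleavage competes with migration, and intermolecular exchange of the two aroyl groups would scramble the units. The whole molecule passes through every step.
- Comparison: against the better step economy of this road the chosen plan sets its convergence. The chrysoeriol pyranone is finished before the coupling, and the second pyranone arises from two complete halves under neutral conditions.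

**Alternative 2:** Ring A of the chrysoeriol unit is cut at C4a–C5 and built onto a 2-aryl-4-pyranone. Thermolysis of the tert-butyl β-ketoester A4 would expel isobutene and give an acylketene. Its enol is a dienylketene that includes the pyranone C=C bond, and 6π-electrocyclisation onto the pyranone CH followed by tautomerisation would give the 5,7-dihydroxyflavone A3 with the bromoaryl group at C8.
- Merits: the position of the aryl group is fixed by the skeleton of A4, so the C6/C8 question of the chosen plan (step 2) does not arise; here this road is better. It also gives the 5,7-diol free and avoids a hindered cross-coupling at C8.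
- Weak points: A4 is an α-aryl-α-pyranonyl 3,5-dioxo ester whose preparation is long. The acylketene has a nearer nucleophile than the pyranone carbon, namely the enol oxygen of its own ketone, and closure through oxygen to a 4-hydroxy-2-pyranone is the usual fate of such systems. A3 is also only half way: the bromide must still be grown into the apigenin unit beside two free phenols.
- Comparison: the chosen plan answers the regiochemical advantage of this road with a short, well-known chrysoeriol synthesis. Its single regiochemical choice is made early on a small compound, where an error is cheap to detect.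

**Alternative 3:** Ring C of the chrysoeriol unit is cut at C4–C4a. The (Z)-3-aryloxy-3-arylacrylic acid A6, with its carboxyl group activated, would acylate the aryloxy ring intramolecularly and give A5, which is the same compound as 21.
- Merits: only one position ortho to the aryloxy oxygen is free, so the closure has no regiochemical choice, and the ring attacked is a strongly activated phloroglucinol ether. The endgame is shared with the chosen plan, and the oxidative chalcone cyclisation beside an aryl iodide (step 5) is avoided. In these respects this road is as good or better.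
- Weak points: A6 requires O-vinylation of a phenol flanked by the biaryl group with control of alkene geometry, since only the Z acid can close. Friedel–Crafts acid threatens the isopropyl ethers, above all the one peri to the carbonyl of the apigenin unit, which would have to be carried through this harshest step. Loss of the phenol by retro-addition competes.
- Comparison: the chosen plan closes its last ring with dilute aqueous acid and builds the chrysoeriol unit by the chalcone route. Against the regiochemical certainty of the A6 closure it sets the fact that 6 has only one free phenol, which leaves the iodination as the one point to verify.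

Key step: step 14

## Route

Step 1
Reactants: 1 2',4',6'-trihydroxyacetophenone
Product: 2 1-(2-hydroxy-4,6-diisopropoxyphenyl)ethanone
Conditions: 2-bromopropane (2.3 equiv), K2CO3, DMF, 60 °C
Reagents that add atoms: 2-bromopropane, CC(C)Br
Why: Williamson etherification; the hydroxyl hydrogen-bonded to the acetyl carbonyl is the least nucleophilic and should stay free when the halide is limited to about two equivalents.

Step 2
Reactants: 2 1-(2-hydroxy-4,6-diisopropoxyphenyl)ethanone
Product: 3 1-(2-hydroxy-3-iodo-4,6-diisopropoxyphenyl)ethanone
Conditions: NIS (1.05 equiv), TFA (10 mol %), MeCN, 0 °C → rt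
Reagents that add atoms: N-iodosuccinimide, O=C1CCC(=O)N1I
Why: Electrophilic aromatic iodination; C3 lies between the small hydroxyl and one isopropoxy group whereas C5 lies between two isopropoxy groups, so iodine should enter C3, as it does in the known iodination of 2-hydroxy-4,6-dimethoxyacetophenone.

Step 3
Reactants: 4 vanillin
Product: 5 4-isopropoxy-3-methoxybenzaldehyde
Conditions: 2-bromopropane, K2CO3, DMF, 70 °C
Reagents that add atoms: 2-bromopropane, CC(C)Br
Why: Williamson etherification of the only phenol; the aldehyde is inert to carbonate.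

Step 4
Reactants: 3 1-(2-hydroxy-3-iodo-4,6-diisopropoxyphenyl)ethanone; 5 4-isopropoxy-3-methoxybenzaldehyde
Product: 6 (E)-1-(2-hydroxy-3-iodo-4,6-diisopropoxyphenyl)-3-(4-isopropoxy-3-methoxyphenyl)prop-2-en-1-one
Conditions: KOH (50% aq.), EtOH, rt
Reagents that add atoms: none
Why: Claisen–Schmidt condensation; the aldehyde cannot enolise, and E1cB dehydration of the aldol gives the conjugated E-enone under thermodynamic control.

Step 5
Reactants: 6 (E)-1-(2-hydroxy-3-iodo-4,6-diisopropoxyphenyl)-3-(4-isopropoxy-3-methoxyphenyl)prop-2-en-1-one
Product: 7 8-iodo-5,7-diisopropoxy-2-(4-isopropoxy-3-methoxyphenyl)-4H-chromen-4-one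
Conditions: I2 (10 mol %), DMSO, 120 °C
Reagents that add atoms: none
Why: Oxidative cyclisation of a 2'-hydroxychalcone (oxa-Michael closure, α-iodination, elimination), with DMSO reoxidising the hydrogen iodide so that iodine is catalytic; the single free phenol, flanked by the iodine, becomes O1 and so places the iodine at C8.

Step 6
Reactants: 8 3-bromo-4-hydroxybenzaldehyde
Product: 9 3-bromo-4-isopropoxybenzaldehyde
Conditions: 2-bromopropane, K2CO3, DMF, 70 °C
Reagents that add atoms: 2-bromopropane, CC(C)Br
Why: Williamson etherification; the phenol para to the formyl group is acidic and alkylates cleanly.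

Step 7
Reactants: 9 3-bromo-4-isopropoxybenzaldehyde
Product: 10 4-isopropoxy-3-(4,4,5,5-tetramethyl-1,3,2-dioxaborolan-2-yl)benzaldehyde
Conditions: B2pin2, Pd(dppf)Cl2 (3 mol %), KOAc, 1,4-dioxane, 90 °C
Reagents that add atoms: bis(pinacolato)diboron, CC1(C)OB(OC1(C)C)B1OC(C)(C)C(C)(C)O1
Why: Miyaura borylation; KOAc is too weak a base to start Suzuki homocoupling and leaves the aldehyde alone.

Step 8
Reactants: 7 8-iodo-5,7-diisopropoxy-2-(4-isopropoxy-3-methoxyphenyl)-4H-chromen-4-one; 10 4-isopropoxy-3-(4,4,5,5-tetramethyl-1,3,2-dioxaborolan-2-yl)benzaldehyde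
Product: 11 3-[5,7-diisopropoxy-2-(4-isopropoxy-3-methoxyphenyl)-4-oxo-4H-chromen-8-yl]-4-isopropoxybenzaldehyde
Conditions: Pd(OAc)2 (5 mol %), SPhos (10 mol %), K3PO4, toluene/H2O (10:1), 90 °C
Reagents that add atoms: none
Why: Suzuki–Miyaura coupling; zerovalent palladium formed from Pd(OAc)2 and the bulky electron-rich biarylphosphine inserts into the aryl iodide and should carry transmetalation and reductive elimination through at the tri-ortho-substituted centre, as in known couplings of 8-iodoflavones with 2-alkoxyarylboronates; aldehyde and chromone tolerate K3PO4.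

Step 9
Reactants: 11 3-[5,7-diisopropoxy-2-(4-isopropoxy-3-methoxyphenyl)-4-oxo-4H-chromen-8-yl]-4-isopropoxybenzaldehyde
Product: 12 8-(5-ethynyl-2-isopropoxyphenyl)-5,7-diisopropoxy-2-(4-isopropoxy-3-methoxyphenyl)-4H-chromen-4-one
Conditions: dimethyl (1-diazo-2-oxopropyl)phosphonate, K2CO3, MeOH/THF (1:1), 0 °C → rt
Reagents that add atoms: dimethyl (1-diazo-2-oxopropyl)phosphonate, CC(=O)C(=[N+]=[N-])P(=O)(OC)OC
Why: Ohira–Bestmann homologation (methanolysis to the diazomethylphosphonate anion, olefination, loss of N2 and 1,2-hydride shift of the alkylidene carbene); carbonate in methanol at room temperature is too mild to open the chromone, which has no enolisable position.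

Step 10
Reactants: 13 2,4,6-trihydroxybenzaldehyde
Product: 14 2-hydroxy-4,6-diisopropoxybenzaldehyde
Conditions: 2-bromopropane (2.2 equiv), K2CO3, DMF, 50 °C
Reagents that add atoms: 2-bromopropane, CC(C)Br
Why: Williamson etherification; as in step 1 the chelated ortho hydroxyl should remain when the halide is limited, and a secondary halide gives little C-alkylation.

Step 11
Reactants: 14 2-hydroxy-4,6-diisopropoxybenzaldehyde
Product: 15 2-(methoxymethoxy)-4,6-diisopropoxybenzaldehyde
Conditions: NaH, DMF, 0 °C; MOMCl, 0 °C → rt
Reagents that add atoms: chloromethyl methyl ether, COCCl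
Why: O-alkylation of the sodium phenoxide with a reactive α-chloro ether; full deprotonation overcomes the hydrogen bond to the aldehyde.

Step 12
Reactants: 15 2-(methoxymethoxy)-4,6-diisopropoxybenzaldehyde
Product: 16 (E)-2-(methoxymethoxy)-4,6-diisopropoxybenzaldehyde oxime
Conditions: NH2OH·HCl, NaOAc, EtOH/H2O, rt
Reagents that add atoms: hydroxylamine hydrochloride, Cl.NO
Why: Oxime condensation in acetate buffer, which the methoxymethyl acetal survives; aryl aldoximes form as the E isomer, and the geometry is lost in the next step anyway.

Step 13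
Reactants: 16 (E)-2-(methoxymethoxy)-4,6-diisopropoxybenzaldehyde oxime
Product: 17 2-(methoxymethoxy)-4,6-diisopropoxybenzonitrile oxide
Conditions: PhI(OAc)2 (1.1 equiv), MeOH, 0 °C; cold work-up, used promptly
Reagents that add atoms: none
Why: Hypervalent-iodine dehydrogenation of an aldoxime (ligand exchange at iodine, then loss of iodobenzene and acetic acid); it is preferred to N-halosuccinimides, which could halogenate the very electron-rich ring, and 2,4,6-trialkoxybenzonitrile oxides are known to be isolable.

Step 14
Reactants: 17 2-(methoxymethoxy)-4,6-diisopropoxybenzonitrile oxide; 12 8-(5-ethynyl-2-isopropoxyphenyl)-5,7-diisopropoxy-2-(4-isopropoxy-3-methoxyphenyl)-4H-chromen-4-one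
Product: 18 8-(5-{3-[2-(methoxymethoxy)-4,6-diisopropoxyphenyl]isoxazol-5-yl}-2-isopropoxyphenyl)-5,7-diisopropoxy-2-(4-isopropoxy-3-methoxyphenyl)-4H-chromen-4-one
Conditions: 17 (1.5 equiv), toluene, 70 °C
Reagents that add atoms: none
Why: Concerted, thermally allowed [3+2] (Huisgen) cycloaddition of the nitrile oxide across the terminal C≡C bond; the closest known reaction is the addition of persistent 2,6-disubstituted benzonitrile oxides to aryl acetylenes, which gives 3,5-diarylisoxazoles. The isoxazole ring is closed in this one intermolecular event, in which the nitrile oxide carbon bonds to the terminal alkyne carbon (the future C3–C4 bond of the apigenin unit) and the oxide oxygen to the internal carbon (the future C2). No stereocenter is formed. The step needs regioselectivity for the 3,5- over the 3,4-disubstituted isoxazole, and the substrate secures it twice: the di-ortho-substituted aryl group on the dipole carbon avoids the substituted alkyne carbon, and the larger frontier-orbital coefficient of an aryl acetylene lies on its terminal carbon, which pairs with the dipole carbon. It also needs chemoselectivity for the alkyne over the pyranone C2=C3 bond of 12, which is trisubstituted, part of a vinylogous ester and screened by the neighbouring aryl groups. The two ortho alkoxy groups of 17 hold back dimerisation to the furoxan, so an excess of the dipole should last at 70 °C, a temperature kept below that at which hindered nitrile oxides rearrange to isocyanates. No base, acid or metal is present, so the isopropyl ethers, the methoxymethyl acetal and the chromone should pass unchanged.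

Step 15
Reactants: 18 8-(5-{3-[2-(methoxymethoxy)-4,6-diisopropoxyphenyl]isoxazol-5-yl}-2-isopropoxyphenyl)-5,7-diisopropoxy-2-(4-isopropoxy-3-methoxyphenyl)-4H-chromen-4-one
Product: 19 8-(5-{(Z)-3-amino-3-[2-(methoxymethoxy)-4,6-diisopropoxyphenyl]prop-2-enoyl}-2-isopropoxyphenyl)-5,7-diisopropoxy-2-(4-isopropoxy-3-methoxyphenyl)-4H-chromen-4-one
Conditions: Mo(CO)6 (1 equiv), MeCN/H2O (10:1), 80 °C
Reagents that add atoms: none
Why: Reductive N–O cleavage of an isoxazole by zerovalent molybdenum (N-coordination, insertion into the N–O bond, protonolysis by water), a known route to β-amino enones; the Z geometry follows from the ring and is held by the N–H···O hydrogen bond, and aryl ethers, acetal and chromone are not reduced.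

Step 16
Reactants: 19 8-(5-{(Z)-3-amino-3-[2-(methoxymethoxy)-4,6-diisopropoxyphenyl]prop-2-enoyl}-2-isopropoxyphenyl)-5,7-diisopropoxy-2-(4-isopropoxy-3-methoxyphenyl)-4H-chromen-4-one
Product: 21 8-[5-(5,7-diisopropoxy-4-oxo-4H-chromen-2-yl)-2-isopropoxyphenyl]-5,7-diisopropoxy-2-(4-isopropoxy-3-methoxyphenyl)-4H-chromen-4-one, via hydroxyaryl 1,3-diketone 20 (not isolated)
Conditions: 2 M aq. HCl, EtOH, 80 °C
Reagents that add atoms: water, O
Why: Acid hydrolysis of the vinylogous amide and of the methoxymethyl acetal gives the o-hydroxyaryl 1,3-diketone, whose only free phenol adds to the ring B carbonyl and dehydrates to the 4-pyranone (flavone cyclodehydration); isopropyl ethers and the existing chromone are stable to dilute acid, and the known conversion of 3-(2-hydroxyaryl)-5-arylisoxazoles into flavones is the model.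

Step 17
Reactants: 21 8-[5-(5,7-diisopropoxy-4-oxo-4H-chromen-2-yl)-2-isopropoxyphenyl]-5,7-diisopropoxy-2-(4-isopropoxy-3-methoxyphenyl)-4H-chromen-4-one
Product: 22 8-[5-(5,7-dihydroxy-4-oxo-4H-chromen-2-yl)-2-hydroxyphenyl]-5,7-dihydroxy-2-(4-hydroxy-3-methoxyphenyl)-4H-chromen-4-one
Conditions: BCl3 (excess), CH2Cl2, −78 → 0 °C; then MeOH, aq. NaHCO3
Reagents that add atoms: none
Why: Lewis-acid dealkylation; the boron-complexed isopropyl ethers ionise in an SN1-like way to 2-chloropropane, the two ethers peri to a carbonyl first, whereas the methyl ether cannot ionise so and should survive, as in known selective removals of isopropyl beside methyl ethers on guaiacyl rings; the low temperature avoids acid-induced ring opening that could move the aryl group from C8 to C6.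

## Compound list

1 | 2',4',6'-trihydroxyacetophenone | CC(=O)c1c(O)cc(O)cc1O | starting material
2 | 1-(2-hydroxy-4,6-diisopropoxyphenyl)ethanone | CC(=O)c1c(O)cc(OC(C)C)cc1OC(C)C | intermediate
3 | 1-(2-hydroxy-3-iodo-4,6-diisopropoxyphenyl)ethanone | CC(=O)c1c(O)c(I)c(OC(C)C)cc1OC(C)C | intermediate
4 | vanillin | COc1cc(C=O)ccc1O | starting material
5 | 4-isopropoxy-3-methoxybenzaldehyde | COc1cc(C=O)ccc1OC(C)C | intermediate
6 | (E)-1-(2-hydroxy-3-iodo-4,6-diisopropoxyphenyl)-3-(4-isopropoxy-3-methoxyphenyl)prop-2-en-1-one | COc1cc(/C=C/C(=O)c2c(O)c(I)c(OC(C)C)cc2OC(C)C)ccc1OC(C)C | intermediate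
7 | 8-iodo-5,7-diisopropoxy-2-(4-isopropoxy-3-methoxyphenyl)-4H-chromen-4-one | COc1cc(-c2cc(=O)c3c(OC(C)C)cc(OC(C)C)c(I)c3o2)ccc1OC(C)C | intermediate
8 | 3-bromo-4-hydroxybenzaldehyde | O=Cc1ccc(O)c(Br)c1 | starting material
9 | 3-bromo-4-isopropoxybenzaldehyde | CC(C)Oc1ccc(C=O)cc1Br | intermediate
10 | 4-isopropoxy-3-(4,4,5,5-tetramethyl-1,3,2-dioxaborolan-2-yl)benzaldehyde | CC(C)Oc1ccc(C=O)cc1B1OC(C)(C)C(C)(C)O1 | intermediate
11 | 3-[5,7-diisopropoxy-2-(4-isopropoxy-3-methoxyphenyl)-4-oxo-4H-chromen-8-yl]-4-isopropoxybenzaldehyde | COc1cc(-c2cc(=O)c3c(OC(C)C)cc(OC(C)C)c(-c4cc(C=O)ccc4OC(C)C)c3o2)ccc1OC(C)C | intermediate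
12 | 8-(5-ethynyl-2-isopropoxyphenyl)-5,7-diisopropoxy-2-(4-isopropoxy-3-methoxyphenyl)-4H-chromen-4-one | COc1cc(-c2cc(=O)c3c(OC(C)C)cc(OC(C)C)c(-c4cc(C#C)ccc4OC(C)C)c3o2)ccc1OC(C)C | intermediate
13 | 2,4,6-trihydroxybenzaldehyde | O=Cc1c(O)cc(O)cc1O | starting material
14 | 2-hydroxy-4,6-diisopropoxybenzaldehyde | CC(C)Oc1cc(O)c(C=O)c(OC(C)C)c1 | intermediate
15 | 2-(methoxymethoxy)-4,6-diisopropoxybenzaldehyde | COCOc1cc(OC(C)C)cc(OC(C)C)c1C=O | intermediate
16 | (E)-2-(methoxymethoxy)-4,6-diisopropoxybenzaldehyde oxime | COCOc1cc(OC(C)C)cc(OC(C)C)c1/C=N/O | intermediate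
17 | 2-(methoxymethoxy)-4,6-diisopropoxybenzonitrile oxide | COCOc1cc(OC(C)C)cc(OC(C)C)c1C#[N+][O-] | intermediate
18 | 8-(5-{3-[2-(methoxymethoxy)-4,6-diisopropoxyphenyl]isoxazol-5-yl}-2-isopropoxyphenyl)-5,7-diisopropoxy-2-(4-isopropoxy-3-methoxyphenyl)-4H-chromen-4-one | COc1cc(-c2cc(=O)c3c(OC(C)C)cc(OC(C)C)c(-c4cc(-c5cc(-c6c(OCOC)cc(OC(C)C)cc6OC(C)C)no5)ccc4OC(C)C)c3o2)ccc1OC(C)C | intermediate
19 | 8-(5-{(Z)-3-amino-3-[2-(methoxymethoxy)-4,6-diisopropoxyphenyl]prop-2-enoyl}-2-isopropoxyphenyl)-5,7-diisopropoxy-2-(4-isopropoxy-3-methoxyphenyl)-4H-chromen-4-one | COc1cc(-c2cc(=O)c3c(OC(C)C)cc(OC(C)C)c(-c4cc(C(=O)/C=C(\N)c5c(OCOC)cc(OC(C)C)cc5OC(C)C)ccc4OC(C)C)c3o2)ccc1OC(C)C | intermediate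
20 | 1-(2-hydroxy-4,6-diisopropoxyphenyl)-3-{3-[5,7-diisopropoxy-2-(4-isopropoxy-3-methoxyphenyl)-4-oxo-4H-chromen-8-yl]-4-isopropoxyphenyl}propane-1,3-dione (formed in the flask in step 16, not isolated) | COc1cc(-c2cc(=O)c3c(OC(C)C)cc(OC(C)C)c(-c4cc(C(=O)CC(=O)c5c(O)cc(OC(C)C)cc5OC(C)C)ccc4OC(C)C)c3o2)ccc1OC(C)C | intermediate
21 | 8-[5-(5,7-diisopropoxy-4-oxo-4H-chromen-2-yl)-2-isopropoxyphenyl]-5,7-diisopropoxy-2-(4-isopropoxy-3-methoxyphenyl)-4H-chromen-4-one | COc1cc(-c2cc(=O)c3c(OC(C)C)cc(OC(C)C)c(-c4cc(-c5cc(=O)c6c(OC(C)C)cc(OC(C)C)cc6o5)ccc4OC(C)C)c3o2)ccc1OC(C)C | intermediate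
22 | 8-[5-(5,7-dihydroxy-4-oxo-4H-chromen-2-yl)-2-hydroxyphenyl]-5,7-dihydroxy-2-(4-hydroxy-3-methoxyphenyl)-4H-chromen-4-one | COc1cc(-c2cc(=O)c3c(O)cc(O)c(-c4cc(-c5cc(=O)c6c(O)cc(O)cc6o5)ccc4O)c3o2)ccc1O | target

## Step count and least certain steps

Total: 17 steps. Longest linear sequence: 10 steps (steps 1, 2, 4, 5, 8, 9, 14, 15, 16, 17, from 1 to 22).

**Step 14 (key step).** The most likely failure is that the cycloaddition is too slow in the temperature window the dipole tolerates. Rearrangement of the nitrile oxide to the aryl isocyanate, or slow dimerisation, would then use up 17 before the valuable alkyne 12 has reacted. The fallback forms the same C3–C4 bond by acetylide addition; it sets out from 12 and 15 and comes back at 21. Deprotonation of 12 with LiN(SiMe3)2 in THF at −78 °C and addition to aldehyde 15 should give the racemic propargylic alcohol F1. MnO2 in CH2Cl2 would oxidise it to the ynone F2. HCl in methanol would remove the methoxymethyl group to give the o-hydroxyaryl ynone F3. With K2CO3 in acetone the phenoxide of F3 should add to the ynone in the 6-endo sense and give 21 directly, so that steps 15 and 16 are bypassed.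

**Step 13.** The oxidation may not stay at the oxime. Electrophilic attack of the oxidant on the ring positions between the alkoxy groups, addition of methanol to the nascent dipole, or loss of the acetal through the acetic acid released would all lower the amount of usable 17. The fallback makes the nitrile oxide by dehydration instead of oxidation; it sets out from 15 and comes back at 17. Oxidation of 15 with NaClO2/NaH2PO4 in the presence of 2-methyl-2-butene should give the benzoic acid F4. Carbodiimide coupling with O-(tert-butyldiphenylsilyl)hydroxylamine would give the O-silyl hydroxamate F5. Triflic anhydride and triethylamine in CH2Cl2 at −40 °C would dehydrate F5 to 17 without any oxidant meeting the ring.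

**Step 8.** Transmetalation to the crowded arylpalladium iodide may be slower than protodeboronation of the ortho-alkoxy boronate 10, and hydrodeiodination of 7 would follow. The fallback changes the nucleophile to an organozinc, which needs no aqueous base; it sets out from 9 and 7 and comes back at 11. Acetalisation of 9 with ethylene glycol (TsOH, toluene, water removal) should give the dioxolane F6. Bromine–lithium exchange with n-BuLi at −78 °C and addition of ZnCl2 would give the arylzinc chloride F7. Negishi coupling of F7 with 7 (Pd(OAc)2, SPhos, THF, 60 °C) would give the biaryl acetal F8, and dilute HCl in THF would release 11.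

**Step 2.** Iodination may take place at C5 between the two isopropoxy groups, or twice. In addition, the aryl iodide of 6 may suffer protodeiodination by hydrogen iodide at 120 °C in step 5. The fallback introduces iodine after the pyranone is formed; it sets out from 2 and comes back at 7. Claisen–Schmidt condensation of 2 with 5 should give the iodine-free chalcone F9. I2 in DMSO would cyclise F9 to the 8-unsubstituted flavone F10. Iodination of F10 (NIS, TFA, MeCN) is then expected at C8, which is flanked by the ring oxygen and one isopropoxy group, and not at C6 between two isopropoxy groups, as is the known preference of 5,7-dialkoxyflavones.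

**Step 10.** Partial etherification may give a mixture: under-alkylation, alkylation of the third hydroxyl and some C-alkylation of the phloroglucinol-type phenoxide. The fallback alkylates exhaustively and then removes one group under chelation control; it sets out from 13 and comes back at 14. Excess 2-bromopropane with K2CO3 in DMF at 80 °C should give 2,4,6-triisopropoxybenzaldehyde F11. One equivalent of BCl3 in CH2Cl2 at −78 °C would cleave only an ether ortho to the aldehyde through the boron chelate; the two ortho ethers are equivalent, so 14 is the single product expected.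

## Further compounds

F1 | step 14 | rac-1-[2-(methoxymethoxy)-4,6-diisopropoxyphenyl]-3-{3-[5,7-diisopropoxy-2-(4-isopropoxy-3-methoxyphenyl)-4-oxo-4H-chromen-8-yl]-4-isopropoxyphenyl}prop-2-yn-1-ol | COc1cc(-c2cc(=O)c3c(OC(C)C)cc(OC(C)C)c(-c4cc(C#CC(O)c5c(OCOC)cc(OC(C)C)cc5OC(C)C)ccc4OC(C)C)c3o2)ccc1OC(C)C
F2 | step 14 | 1-[2-(methoxymethoxy)-4,6-diisopropoxyphenyl]-3-{3-[5,7-diisopropoxy-2-(4-isopropoxy-3-methoxyphenyl)-4-oxo-4H-chromen-8-yl]-4-isopropoxyphenyl}prop-2-yn-1-one | COc1cc(-c2cc(=O)c3c(OC(C)C)cc(OC(C)C)c(-c4cc(C#CC(=O)c5c(OCOC)cc(OC(C)C)cc5OC(C)C)ccc4OC(C)C)c3o2)ccc1OC(C)C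
F3 | step 14 | 1-(2-hydroxy-4,6-diisopropoxyphenyl)-3-{3-[5,7-diisopropoxy-2-(4-isopropoxy-3-methoxyphenyl)-4-oxo-4H-chromen-8-yl]-4-isopropoxyphenyl}prop-2-yn-1-one | COc1cc(-c2cc(=O)c3c(OC(C)C)cc(OC(C)C)c(-c4cc(C#CC(=O)c5c(O)cc(OC(C)C)cc5OC(C)C)ccc4OC(C)C)c3o2)ccc1OC(C)C
F4 | step 13 | 2-(methoxymethoxy)-4,6-diisopropoxybenzoic acid | COCOc1cc(OC(C)C)cc(OC(C)C)c1C(=O)O
F5 | step 13 | N-[(tert-butyldiphenylsilyl)oxy]-2-(methoxymethoxy)-4,6-diisopropoxybenzamide | COCOc1cc(OC(C)C)cc(OC(C)C)c1C(=O)NO[Si](c1ccccc1)(c1ccccc1)C(C)(C)C
F6 | step 8 | 2-(3-bromo-4-isopropoxyphenyl)-1,3-dioxolane | CC(C)Oc1ccc(C2OCCO2)cc1Br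
F7 | step 8 | [5-(1,3-dioxolan-2-yl)-2-isopropoxyphenyl]zinc chloride | CC(C)Oc1ccc(C2OCCO2)cc1[Zn]Cl
F8 | step 8 | 8-[5-(1,3-dioxolan-2-yl)-2-isopropoxyphenyl]-5,7-diisopropoxy-2-(4-isopropoxy-3-methoxyphenyl)-4H-chromen-4-one | COc1cc(-c2cc(=O)c3c(OC(C)C)cc(OC(C)C)c(-c4cc(C5OCCO5)ccc4OC(C)C)c3o2)ccc1OC(C)C
F9 | step 2 | (E)-1-(2-hydroxy-4,6-diisopropoxyphenyl)-3-(4-isopropoxy-3-methoxyphenyl)prop-2-en-1-one | COc1cc(/C=C/C(=O)c2c(O)cc(OC(C)C)cc2OC(C)C)ccc1OC(C)C
F10 | step 2 | 5,7-diisopropoxy-2-(4-isopropoxy-3-methoxyphenyl)-4H-chromen-4-one | COc1cc(-c2cc(=O)c3c(OC(C)C)cc(OC(C)C)cc3o2)ccc1OC(C)C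
F11 | step 10 | 2,4,6-triisopropoxybenzaldehyde | CC(C)Oc1cc(OC(C)C)c(C=O)c(OC(C)C)c1
A1 | alternative 1 | 1-(2-hydroxy-4,6-diisopropoxyphenyl)-3-{3-[2-hydroxy-4,6-diisopropoxy-3-[3-(4-isopropoxy-3-methoxyphenyl)-3-oxopropanoyl]phenyl]-4-isopropoxyphenyl}propane-1,3-dione | COc1cc(C(=O)CC(=O)c2c(OC(C)C)cc(OC(C)C)c(-c3cc(C(=O)CC(=O)c4c(O)cc(OC(C)C)cc4OC(C)C)ccc3OC(C)C)c2O)ccc1OC(C)C
A2 | alternative 1 | 2-acetyl-3,5-diisopropoxyphenyl 3-[3-acetyl-4,6-diisopropoxy-2-(4-isopropoxy-3-methoxybenzoyloxy)phenyl]-4-isopropoxybenzoate | COc1cc(C(=O)Oc2c(C(C)=O)c(OC(C)C)cc(OC(C)C)c2-c2cc(C(=O)Oc3cc(OC(C)C)cc(OC(C)C)c3C(C)=O)ccc2OC(C)C)ccc1OC(C)C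
A3 | alternative 2 | 8-(5-bromo-2-isopropoxyphenyl)-5,7-dihydroxy-2-(4-isopropoxy-3-methoxyphenyl)-4H-chromen-4-one | COc1cc(-c2cc(=O)c3c(O)cc(O)c(-c4cc(Br)ccc4OC(C)C)c3o2)ccc1OC(C)C
A4 | alternative 2 | rac-tert-butyl 4-(5-bromo-2-isopropoxyphenyl)-4-[6-(4-isopropoxy-3-methoxyphenyl)-4-oxo-4H-pyran-2-yl]-3-oxobutanoate | COc1cc(-c2cc(=O)cc(C(c3cc(Br)ccc3OC(C)C)C(=O)CC(=O)OC(C)(C)C)o2)ccc1OC(C)C
A5 | alternative 3 | 8-[5-(5,7-diisopropoxy-4-oxo-4H-chromen-2-yl)-2-isopropoxyphenyl]-5,7-diisopropoxy-2-(4-isopropoxy-3-methoxyphenyl)-4H-chromen-4-one (identical with 21) | COc1cc(-c2cc(=O)c3c(OC(C)C)cc(OC(C)C)c(-c4cc(-c5cc(=O)c6c(OC(C)C)cc(OC(C)C)cc6o5)ccc4OC(C)C)c3o2)ccc1OC(C)C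
A6 | alternative 3 | (Z)-3-{2-[5-(5,7-diisopropoxy-4-oxo-4H-chromen-2-yl)-2-isopropoxyphenyl]-3,5-diisopropoxyphenoxy}-3-(4-isopropoxy-3-methoxyphenyl)prop-2-enoic acid | COc1cc(/C(=C/C(=O)O)Oc2cc(OC(C)C)cc(OC(C)C)c2-c2cc(-c3cc(=O)c4c(OC(C)C)cc(OC(C)C)cc4o3)ccc2OC(C)C)ccc1OC(C)C
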